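Prostanoid numbering is used: C1 = ester carbon, C4 = secondary acetate, ring = C8–C12 (C9 ketone, C12 tertiary acetate), C13–C20 = dienyl chain. Enabling feature: in the 5-alkylidenecyclopent-2-enone ring, the hydrogen on C7 is cis to the C9 carbonyl across the exocyclic C7=C8 bond, C10=C11 is a ring-locked (Z)-olefin, and C12 is quaternary. The target is therefore the syn H/acyl adduct, and an isomer, of an open-chain (Z)-enal that carries a C7≡C8 alkyne.
Last disconnection, the only carbocycle: C8–C9, by 5-exo-dig rhodium-catalysed alkyne hydroacylation of acyclic aldehyde 25. The ring, the ketone, the (7E)-olefin and the whole cross-conjugated trienone all form in the final step.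
C6–C7: Sonogashira union of alkynol 15 (C7–C20) with (Z)-iodoalkene 22 (C1–C6), whose C4 centre is set by Noyori transfer hydrogenation.
C12: Sharpless epoxidation of enynol 10. The oxirane O–C8–C12 is a temporary ring, and its strain-releasing fragmentation leaves C12–OH with its configuration and unveils the C7≡C8 alkyne.
C13–C20 and C9–C11: copper-mediated sp–sp3 couplings, hydroalumination/iodination, Sonogashira coupling and cis-semihydrogenations. Order of rings: oxirane (made in step 7, opened in step 10), then cyclopentenone (step 19).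
Key step: step 19

Remark on the chemistry: BINAP serves in step 19 only as a bite-angle ligand. No stereocentre is created there, so the antipode better matched to 25 is chosen by experiment.

Step 1
Reactants: 1 1-bromopent-2-yne; 2 prop-2-yn-1-ol
Product: 3 octa-2,5-diyn-1-ol
Conditions: CuI (cat.), K2CO3, DMF, rt
Reagents that add atoms: none
Why: Copper acetylide alkylation (sp–sp3 coupling) of the propargylic bromide should give the skipped diyne, and the weak carbonate base avoids isomerisation to allenes.

Step 2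
Reactants: 3 octa-2,5-diyn-1-ol
Product: 4 (2Z,5Z)-octa-2,5-dien-1-ol
Conditions: H2 (1 atm), Ni(OAc)2·4H2O/NaBH4 (nickel boride made in situ), H2NCH2CH2NH2, EtOH, rt
Reagents that add atoms: none
Why: cis-Semihydrogenation on amine-poisoned nickel boride adds hydrogen syn to both alkynes and should stop at the (Z,Z)-diene.

Step 3
Reactants: 4 (2Z,5Z)-octa-2,5-dien-1-ol
Product: 5 (2Z,5Z)-1-bromoocta-2,5-diene
Conditions: CBr4, PPh3, CH2Cl2, 0 °C
Reagents that add atoms: tetrabromomethane BrC(Br)(Br)Br
Why: The Appel reaction displaces the oxyphosphonium ion by SN2 under neutral conditions, so the allylic (Z)-olefin should neither transpose nor isomerise.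

Step 4
Reactants: 5 (2Z,5Z)-1-bromoocta-2,5-diene; 2 prop-2-yn-1-ol
Product: 6 (5Z,8Z)-undeca-5,8-dien-2-yn-1-ol
Conditions: CuI (cat.), K2CO3, DMF, rt
Reagents that add atoms: none
Why: Copper acetylide allylation (SN2-type coupling of an allylic bromide with a terminal alkyne) should give the linear 1,4-enyne with the (Z)-geometry retained.

Step 5
Reactants: 6 (5Z,8Z)-undeca-5,8-dien-2-yn-1-ol
Product: 8 (2Z,5Z,8Z)-3-iodoundeca-2,5,8-trien-1-ol, via cyclic sodium alkenylalanate 7 (not isolated)
Conditions: NaAlH2(OCH2CH2OMe)2, THF, 0 °C to rt; then I2, THF, −78 °C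
Reagents that add atoms: iodine II
Why: Hydroxyl-directed trans-hydroalumination of the propargylic alcohol puts aluminium on C3 in a five-membered alanate, and iodinolysis with retention should give one regio- and stereoisomer, while the isolated olefins are inert.

Step 6
Reactants: 8 (2Z,5Z,8Z)-3-iodoundeca-2,5,8-trien-1-ol; 9 3,3-diethoxyprop-1-yne
Product: 10 (2Z,5Z,8Z)-3-(3,3-diethoxyprop-1-yn-1-yl)undeca-2,5,8-trien-1-ol
Conditions: PdCl2(PPh3)2 (3 mol %), CuI (6 mol %), Et3N, THF, rt
Reagents that add atoms: none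
Why: Sonogashira coupling proceeds with retention at the alkenyl iodide, so the C9–C11 arm, with C9 already at the aldehyde level as its acetal, ends up cis to CH2OH.

Step 7
Reactants: 10 (2Z,5Z,8Z)-3-(3,3-diethoxyprop-1-yn-1-yl)undeca-2,5,8-trien-1-ol
Product: 11 [(2R,3S)-3-(3,3-diethoxyprop-1-yn-1-yl)-3-[(2Z,5Z)-octa-2,5-dien-1-yl]oxiran-2-yl]methanol
Conditions: Ti(OiPr)4 (10 mol %), D-(−)-diisopropyl tartrate (12 mol %), t-BuOOH, 4 Å molecular sieves, CH2Cl2, −20 °C
Reagents that add atoms: tert-butyl hydroperoxide CC(C)(C)OO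
Why: The Katsuki–Sharpless asymmetric epoxidation touches only the allylic alcohol olefin, and D-(−)-tartrate delivers oxygen in the sense nerol to (2R,3S)-epoxide, which sets the future C12 centre together with the sacrificial C8 centre.

Step 8
Reactants: 11 [(2R,3S)-3-(3,3-diethoxyprop-1-yn-1-yl)-3-[(2Z,5Z)-octa-2,5-dien-1-yl]oxiran-2-yl]methanol
Product: 12 (2S,3S)-2-(chloromethyl)-3-(3,3-diethoxyprop-1-yn-1-yl)-3-[(2Z,5Z)-octa-2,5-dien-1-yl]oxirane
Conditions: PPh3, CCl4, NaHCO3, reflux
Reagents that add atoms: tetrachloromethane ClC(Cl)(Cl)Cl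
Why: The Appel chlorination converts the primary alcohol under neutral conditions without opening the alkynyl-deactivated oxirane; only the descriptor at the CH centre changes, not its geometry.

Step 9
Reactants: 12 (2S,3S)-2-(chloromethyl)-3-(3,3-diethoxyprop-1-yn-1-yl)-3-[(2Z,5Z)-octa-2,5-dien-1-yl]oxirane
Product: 13 (2S,3S)-2-(chloromethyl)-3-[(1Z)-3,3-diethoxyprop-1-en-1-yl]-3-[(2Z,5Z)-octa-2,5-dien-1-yl]oxirane
Conditions: H2 (1 atm), Pd/CaCO3 poisoned by Pb(OAc)2 (Lindlar catalyst), quinoline, EtOAc, rt
Reagents that add atoms: none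
Why: Lindlar semihydrogenation adds hydrogen syn to the only alkyne in the molecule and should give the (Z)-olefin that becomes the ring bond C10=C11.

Step 10
Reactants: 13 (2S,3S)-2-(chloromethyl)-3-[(1Z)-3,3-diethoxyprop-1-en-1-yl]-3-[(2Z,5Z)-octa-2,5-dien-1-yl]oxirane
Product: 15 (2Z,4S,6Z,9Z)-1,1-diethoxy-4-ethynyldodeca-2,6,9-trien-4-ol, via dilithium alkoxide acetylide 14 (not isolated)
Conditions: LiN(iPr)2 (3.3 equiv), THF, −78 to −40 °C; then H2O
Reagents that add atoms: none
Why: In this epoxy chloride to propargylic alcohol fragmentation (double elimination), deprotonation at CH2Cl opens the strained oxirane at the C8–O bond and loss of HCl gives the alkyne; the C12–O bond is never broken, so the tertiary carbinol keeps its configuration.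

Step 11
Reactants: 16 methyl 4-chloro-4-oxobutanoate; 17 bis(trimethylsilyl)acetylene
Product: 18 methyl 4-oxo-6-(trimethylsilyl)hex-5-ynoate
Conditions: AlCl3, CH2Cl2, 0 °C
Reagents that add atoms: none
Why: Friedel–Crafts-type acylative ipso-desilylation of the bis-silylalkyne should stop after one acylation because the ynone formed is deactivated.

Step 12
Reactants: 18 methyl 4-oxo-6-(trimethylsilyl)hex-5-ynoate
Product: 19 methyl (4R)-4-hydroxy-6-(trimethylsilyl)hex-5-ynoate
Conditions: RuCl(p-cymene)[(R,R)-TsDPEN] (1 mol %), KOH (1 mol %), iPrOH, rt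
Reagents that add atoms: none
Why: Noyori asymmetric transfer hydrogenation distinguishes the alkynyl and alkyl flanks of the ynone, and the (R,R)-catalyst should deliver hydride to give the (R)-propargylic alcohol, which sets C4.

Step 13
Reactants: 19 methyl (4R)-4-hydroxy-6-(trimethylsilyl)hex-5-ynoate
Product: 20 methyl (4R)-4-acetoxy-6-(trimethylsilyl)hex-5-ynoate
Conditions: Ac2O, pyridine, DMAP (cat.), CH2Cl2, 0 °C to rt
Reagents that add atoms: acetic anhydride CC(=O)OC(C)=O
Why: DMAP-catalysed acylation caps the γ-hydroxy ester before it can lactonise and installs the C4 acetate of the target.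

Step 14
Reactants: 20 methyl (4R)-4-acetoxy-6-(trimethylsilyl)hex-5-ynoate
Product: 21 methyl (4R)-4-acetoxy-6-iodohex-5-ynoate
Conditions: N-iodosuccinimide, AgNO3 (10 mol %), DMF, rt, dark
Reagents that add atoms: N-iodosuccinimide O=C1CCC(=O)N1I
Why: Silver-catalysed iododesilylation (electrophilic ipso-substitution at the alkynylsilane) turns C–SiMe3 directly into C–I under neutral conditions that spare the ester and the acetate.

Step 15
Reactants: 21 methyl (4R)-4-acetoxy-6-iodohex-5-ynoate
Product: 22 methyl (4R,5Z)-4-acetoxy-6-iodohex-5-enoate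
Conditions: 2-nitrobenzenesulfonohydrazide, Et3N, THF–iPrOH, rt
Reagents that add atoms: none
Why: Diimide reduction transfers two hydrogens in a concerted syn fashion to the iodoalkyne and should give the (Z)-iodoalkene without touching the C–I bond, the ester or the acetate.

Step 16
Reactants: 15 (2Z,4S,6Z,9Z)-1,1-diethoxy-4-ethynyldodeca-2,6,9-trien-4-ol; 22 methyl (4R,5Z)-4-acetoxy-6-iodohex-5-enoate
Product: 23 methyl (4R,5Z,9S,11Z,14Z)-4-acetoxy-9-[(1Z)-3,3-diethoxyprop-1-en-1-yl]-9-hydroxyheptadeca-5,11,14-trien-7-ynoate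
Conditions: Pd(PPh3)4 (5 mol %), CuI (10 mol %), Et3N, THF, rt
Reagents that add atoms: none
Why: In this Sonogashira coupling, oxidative addition of zerovalent palladium to the alkenyl iodide is much faster at room temperature than ionisation of the allylic acetate and occurs with retention (5Z), and keeping C12–OH free avoids the copper allenylidene chemistry of terminal propargylic esters.

Step 17
Reactants: 23 methyl (4R,5Z,9S,11Z,14Z)-4-acetoxy-9-[(1Z)-3,3-diethoxyprop-1-en-1-yl]-9-hydroxyheptadeca-5,11,14-trien-7-ynoate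
Product: 24 methyl (4R,5Z,9S,11Z,14Z)-4,9-diacetoxy-9-[(1Z)-3,3-diethoxyprop-1-en-1-yl]heptadeca-5,11,14-trien-7-ynoate
Conditions: Ac2O, DMAP, Et3N, CH2Cl2, rt
Reagents that add atoms: acetic anhydride CC(=O)OC(C)=O
Why: DMAP-catalysed acetylation should reach the tertiary alcohol because its slim alkynyl substituent keeps the hydroxyl accessible, and no stereocentre is touched.

Step 18
Reactants: 24 methyl (4R,5Z,9S,11Z,14Z)-4,9-diacetoxy-9-[(1Z)-3,3-diethoxyprop-1-en-1-yl]heptadeca-5,11,14-trien-7-ynoate
Product: 25 methyl (4R,5Z,9S,11Z,14Z)-4,9-diacetoxy-9-[(1Z)-3-oxoprop-1-en-1-yl]heptadeca-5,11,14-trien-7-ynoate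
Conditions: aq. oxalic acid on SiO2, CH2Cl2, 0 °C to rt; used without delay
Reagents that add atoms: water O
Why: Acid-catalysed acetal hydrolysis through the allyl-stabilised oxocarbenium ion should be much faster than ionisation of the acetates, and the (Z)-enal cannot isomerise through a dienol because C12 carries no hydrogen.

Step 19
Reactants: 25 methyl (4R,5Z,9S,11Z,14Z)-4,9-diacetoxy-9-[(1Z)-3-oxoprop-1-en-1-yl]heptadeca-5,11,14-trien-7-ynoate
Product: 26 17,18-dehydro-clavulone I, methyl (4R,5Z,7E,12S,14Z,17Z)-4,12-diacetoxy-9-oxoprosta-5,7,10,14,17-pentaenoate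
Conditions: [Rh(cod)2]BF4 (10 mol %), BINAP (10 mol %), activated under H2 then Ar, CH2Cl2, rt
Reagents that add atoms: none
Why: Oxidative addition of the formyl C9–H bond to the cationic monovalent rhodium centre gives an acyl hydride of trivalent rhodium held by the C7≡C8 alkyne, syn hydrometalation then places H on C7 and Rh on C8 (six-membered acyl alkenyl rhodacycle), and reductive elimination forges C8–C9. The closest known reaction type is the cationic Rh/BINAP-catalysed cis-hydroacylation of 5-alkynals to (E)-2-alkylidenecyclopentanones (intramolecular alkyne hydroacylation). The single ring C8–C12 closes in the 5-exo-dig mode. No stereocentre is created, C4 and C12 are spectators, and the new C7=C8 bond is fixed as E because H and acyl arrive on the same side of the alkyne, while the 5Z, 14Z and 17Z olefins are not involved. The step needs exo/syn over 6-endo addition, cyclisation over decarbonylation, and survival of two activated acetates: the (Z)-C10=C11 bond and the quaternary C12 (Thorpe–Ingold effect) hold formyl and alkyne together for fast chelation, endo closure would demand a trans addition, and the enal deactivates C12 towards ionisation. In one neutral, fully atom-economic operation the acyclic isomer becomes the complete cross-conjugated trienone, so this base- and nucleophile-sensitive chromophore never has to survive a later step.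

Compound list
1 | 1-bromopent-2-yne | CCC#CCBr | starting material
2 | prop-2-yn-1-ol | C#CCO | starting material
3 | octa-2,5-diyn-1-ol | CCC#CCC#CCO | intermediate
4 | (2Z,5Z)-octa-2,5-dien-1-ol | CC/C=C\C/C=C\CO | intermediate
5 | (2Z,5Z)-1-bromoocta-2,5-diene | CC/C=C\C/C=C\CBr | intermediate
6 | (5Z,8Z)-undeca-5,8-dien-2-yn-1-ol | CC/C=C\C/C=C\CC#CCO | intermediate
7 | cyclic sodium alkenylalanate (1,2-oxaluminole ate complex, not isolated) | [Na+].COCCO[Al-]1(OCCOC)OCC=C1C/C=C\C/C=C\CC | intermediate
8 | (2Z,5Z,8Z)-3-iodoundeca-2,5,8-trien-1-ol | CC/C=C\C/C=C\C/C(I)=C/CO | intermediate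
9 | 3,3-diethoxyprop-1-yne | C#CC(OCC)OCC | starting material
10 | (2Z,5Z,8Z)-3-(3,3-diethoxyprop-1-yn-1-yl)undeca-2,5,8-trien-1-ol | CC/C=C\C/C=C\C/C(C#CC(OCC)OCC)=C/CO | intermediate
11 | [(2R,3S)-3-(3,3-diethoxyprop-1-yn-1-yl)-3-[(2Z,5Z)-octa-2,5-dien-1-yl]oxiran-2-yl]methanol | CC/C=C\C/C=C\C[C@@]1(C#CC(OCC)OCC)O[C@@H]1CO | intermediate
12 | (2S,3S)-2-(chloromethyl)-3-(3,3-diethoxyprop-1-yn-1-yl)-3-[(2Z,5Z)-octa-2,5-dien-1-yl]oxirane | CC/C=C\C/C=C\C[C@@]1(C#CC(OCC)OCC)O[C@@H]1CCl | intermediate
13 | (2S,3S)-2-(chloromethyl)-3-[(1Z)-3,3-diethoxyprop-1-en-1-yl]-3-[(2Z,5Z)-octa-2,5-dien-1-yl]oxirane | CC/C=C\C/C=C\C[C@@]1(/C=C\C(OCC)OCC)O[C@@H]1CCl | intermediate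
14 | dilithium alkoxide acetylide of 15 (not isolated) | [Li+].[Li+].CC/C=C\C/C=C\C[C@@]([O-])(C#[C-])/C=C\C(OCC)OCC | intermediate
15 | (2Z,4S,6Z,9Z)-1,1-diethoxy-4-ethynyldodeca-2,6,9-trien-4-ol | CC/C=C\C/C=C\C[C@@](O)(C#C)/C=C\C(OCC)OCC | intermediate
16 | methyl 4-chloro-4-oxobutanoate | COC(=O)CCC(=O)Cl | starting material
17 | bis(trimethylsilyl)acetylene | C[Si](C)(C)C#C[Si](C)(C)C | starting material
18 | methyl 4-oxo-6-(trimethylsilyl)hex-5-ynoate | COC(=O)CCC(=O)C#C[Si](C)(C)C | intermediate
19 | methyl (4R)-4-hydroxy-6-(trimethylsilyl)hex-5-ynoate | COC(=O)CC[C@@H](O)C#C[Si](C)(C)C | intermediate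
20 | methyl (4R)-4-acetoxy-6-(trimethylsilyl)hex-5-ynoate | COC(=O)CC[C@@H](OC(C)=O)C#C[Si](C)(C)C | intermediate
21 | methyl (4R)-4-acetoxy-6-iodohex-5-ynoate | COC(=O)CC[C@@H](OC(C)=O)C#CI | intermediate
22 | methyl (4R,5Z)-4-acetoxy-6-iodohex-5-enoate | COC(=O)CC[C@@H](OC(C)=O)/C=C\I | intermediate
23 | methyl (4R,5Z,9S,11Z,14Z)-4-acetoxy-9-[(1Z)-3,3-diethoxyprop-1-en-1-yl]-9-hydroxyheptadeca-5,11,14-trien-7-ynoate | CC/C=C\C/C=C\C[C@@](O)(C#C/C=C\[C@@H](CCC(=O)OC)OC(C)=O)/C=C\C(OCC)OCC | intermediate
24 | methyl (4R,5Z,9S,11Z,14Z)-4,9-diacetoxy-9-[(1Z)-3,3-diethoxyprop-1-en-1-yl]heptadeca-5,11,14-trien-7-ynoate | CC/C=C\C/C=C\C[C@@](OC(C)=O)(C#C/C=C\[C@@H](CCC(=O)OC)OC(C)=O)/C=C\C(OCC)OCC | intermediate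
25 | methyl (4R,5Z,9S,11Z,14Z)-4,9-diacetoxy-9-[(1Z)-3-oxoprop-1-en-1-yl]heptadeca-5,11,14-trien-7-ynoate | CC/C=C\C/C=C\C[C@@](OC(C)=O)(C#C/C=C\[C@@H](CCC(=O)OC)OC(C)=O)/C=C\C=O | intermediate
26 | 17,18-dehydro-clavulone I, methyl (4R,5Z,7E,12S,14Z,17Z)-4,12-diacetoxy-9-oxoprosta-5,7,10,14,17-pentaenoate | CC/C=C\C/C=C\C[C@]1(OC(C)=O)C=CC(=O)/C1=C/C=C\[C@@H](CCC(=O)OC)OC(C)=O | target

Total step count: 19. Longest linear sequence: 14 steps (steps 1–10, then 16–19); steps 11–15 form the convergent C1–C6 branch.

Steps most likely to fail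

Step 19. The acyl rhodium hydride may decarbonylate, rhodium may induce migration of the propargylic acetate, or the metal may chain-walk in the skipped diene before the ring closes. The fallback sets out from 25 and comes back at 26. It makes the C8–C9 bond at the alcohol oxidation level by the nickel-catalysed reductive cyclisation of alkynals (Ni(cod)2, PBu3, Et3SiH, THF, rt). Zerovalent nickel couples C9=O and C7≡C8 to an oxanickelacycle, and the silane delivers H to C7 syn to C9. This should give the 9-triethylsilyloxy cyclopentene F1 with the same geometry, here (7Z), as both C9 epimers, which does not matter. HF·pyridine in THF frees the bis-allylic cyclopentenol F2, and MnO2 in CH2Cl2 oxidises it to 26.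

Step 18. Acid may ionise the doubly activated tertiary acetate, or reversible conjugate addition of water may isomerise the liberated enal from Z to E. The fallback sets out from 23 and comes back at 26. The acetal is cleaved before acetylation (aq. oxalic acid on SiO2), so the free C12 hydroxyl captures the aldehyde as the cyclic hemiacetal F3. This temporary 2,5-dihydrofuran ring locks C10=C11 as Z and carries no ionisable ester. The rhodium catalyst of step 19 acts on the small equilibrium share of open hydroxy enal and should give the 12-hydroxy trienone F4. Ac2O, DMAP and Et3N in CH2Cl2 then acetylate the tertiary alcohol to 26.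

Step 10. Deprotonation at allylic C13 or at C9 may compete, with vinylogous opening of the alkenyl oxirane in place of the wanted elimination. The fallback sets out from 12 and comes back at 15. The fragmentation is run on the more robust alkynyl oxirane before the semihydrogenation. LiN(iPr)2 in THF at −78 °C followed by Me3SiCl should give the bis-silylated diynol F5, in which the new alkyne is shielded. Lindlar hydrogenation then reduces only the acetal-bearing alkyne to the bis-silylated (Z)-enynol F6, and K2CO3 in MeOH removes both silyl groups to give 15.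

Further compounds
F1 | step 19 | 9-triethylsilyloxy cyclopentene (9-deoxo-9-triethylsilyloxy analogue of 26, both C9 epimers) | CC/C=C\C/C=C\C[C@]1(OC(C)=O)C=CC(O[Si](CC)(CC)CC)/C1=C/C=C\[C@@H](CCC(=O)OC)OC(C)=O
F2 | step 19 | bis-allylic cyclopentenol (9-deoxo-9-hydroxy analogue of 26, both C9 epimers) | CC/C=C\C/C=C\C[C@]1(OC(C)=O)C=CC(O)/C1=C/C=C\[C@@H](CCC(=O)OC)OC(C)=O
F3 | step 18 | cyclic hemiacetal (5-hydroxy-2,5-dihydrofuran from 23, both anomers) | CC/C=C\C/C=C\C[C@@]1(C#C/C=C\[C@@H](CCC(=O)OC)OC(C)=O)C=CC(O)O1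
F4 | step 18 | 12-hydroxy trienone (12-O-deacetyl analogue of 26) | CC/C=C\C/C=C\C[C@]1(O)C=CC(=O)/C1=C/C=C\[C@@H](CCC(=O)OC)OC(C)=O
F5 | step 10 | bis-silylated diynol (O,C-bis(trimethylsilyl) 1,4-diyn-3-ol) | CC/C=C\C/C=C\C[C@@](O[Si](C)(C)C)(C#C[Si](C)(C)C)C#CC(OCC)OCC
F6 | step 10 | bis-silylated (Z)-enynol (O,C-bis(trimethylsilyl) derivative of 15) | CC/C=C\C/C=C\C[C@@](O[Si](C)(C)C)(C#C[Si](C)(C)C)/C=C\C(OCC)OCC
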